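**Plan**
- Retrosynthesis: first remove the allyl group at C-6 (enolate allylation), then cut C1–C6 and C4–C5 of the cyclohexenone together ([4+2]), then the ester C–O bond, then the crotylation bond of the side chain.
- Enabling feature: the benzylic hydroxyl is γ to the ring ketone (O–CHAr–CHMe–C6–C1=O). C-1 can therefore be carried as a ketene acetal carbon bound to that oxygen, which tethers a diene to the C6/C5 vinyl group. The C2=C3 alkene between C1=O and C4–OMe of the 4-methoxycyclohex-2-enone ring is the retron of a 1,1,4-trioxygenated diene.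
- Forward order: syn-crotylation, esterification, diene formation; the carbocycle and a temporary cis-fused tetrahydrofuran (a hexahydrobenzofuran ketal) then form together, and fluoride opens the ketal ring to the enone and the free hydroxyl. Allylation closes the route.
- Stereochemistry: the two side-chain centres come from catalyst-controlled (Z)-crotylboration. C-4 comes from the cycloaddition (enol ether geometry plus π-facial control by the methyl-bearing centre). The quaternary C-6 comes from the allylation, anti to the 4-methoxy group and to the bulk of the side chain.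

Key step: step 6

Assumption: 4-methoxybut-2-ynoic acid (5) is taken as a purchasable building block.

Step 1
Reactants: 1 3,4-dimethoxybenzaldehyde; 2 (Z)-crotylboronic acid pinacol ester
Product: 4 (1S,2R)-1-(3,4-dimethoxyphenyl)-2-methylbut-3-en-1-ol, via pinacol borate ester 3 (not isolated)
Conditions: (S)-TRIP phosphoric acid (5 mol %), toluene, −30 °C; aqueous NaHCO3 work-up
Reagents that add atoms: none
Why: Chiral-phosphoric-acid-catalysed crotylboration through a closed chair transition state should translate the (Z)-crotyl geometry into the syn methyl/hydroxyl relationship, and the catalyst antipode expected to give the (1S) carbinol fixes both centres as (1S,2R) (the other antipode would be used if the sense were opposite).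

Step 2
Reactants: 4 (1S,2R)-1-(3,4-dimethoxyphenyl)-2-methylbut-3-en-1-ol; 5 4-methoxybut-2-ynoic acid
Product: 6 (1S,2R)-1-(3,4-dimethoxyphenyl)-2-methylbut-3-en-1-yl 4-methoxybut-2-ynoate
Conditions: N,N'-diisopropylcarbodiimide, DMAP (10 mol %), CH2Cl2, 0 °C to rt
Reagents that add atoms: none
Why: Carbodiimide (Steglich-type) esterification of a secondary benzylic alcohol; low temperature and catalytic DMAP should limit conjugate addition to the ynoate, and no stereocentre is touched.

Step 3
Reactants: 6 (1S,2R)-1-(3,4-dimethoxyphenyl)-2-methylbut-3-en-1-yl 4-methoxybut-2-ynoate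
Product: 7 (1S,2R)-1-(3,4-dimethoxyphenyl)-2-methylbut-3-en-1-yl (2Z)-4-methoxybut-2-enoate
Conditions: H2 (1 atm), Pd on CaCO3 poisoned with Pb(OAc)2 (Lindlar catalyst), quinoline, EtOAc, rt, stopped after one equivalent of H2
Reagents that add atoms: none
Why: Lindlar semihydrogenation delivers H2 syn to the alkyne to give the (Z)-enoate, and the poisoned catalyst should leave the terminal alkene, the benzylic C–O bond and the arene untouched.

Step 4
Reactants: 7 (1S,2R)-1-(3,4-dimethoxyphenyl)-2-methylbut-3-en-1-yl (2Z)-4-methoxybut-2-enoate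
Product: 9 (1S,2R)-1-(3,4-dimethoxyphenyl)-2-methylbut-3-en-1-yl (3E)-4-methoxybut-3-enoate, via lithium dienolate 8 (not isolated)
Conditions: LDA (LiN(i-Pr)2, 1.2 equiv), THF, −78 °C; then AcOH, −78 °C
Reagents that add atoms: none
Why: Deconjugative protonation: in the (Z)-enoate the s-cis ester carbonyl directs LDA to a γ-hydrogen, 1,3-allylic strain keeps the γ-methoxy group away from the ester so that the new enol ether is (E), and kinetic α-protonation of dienolate 8 gives the β,γ-unsaturated ester.

Step 5
Reactants: 9 (1S,2R)-1-(3,4-dimethoxyphenyl)-2-methylbut-3-en-1-yl (3E)-4-methoxybut-3-enoate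
Product: 11 tert-butyl({(1E,3E)-1-{[(1S,2R)-1-(3,4-dimethoxyphenyl)-2-methylbut-3-en-1-yl]oxy}-4-methoxybuta-1,3-dien-1-yl}oxy)dimethylsilane, via lithium dienolate 10 (not isolated)
Conditions: LDA (1.1 equiv), THF, −78 °C; then t-BuMe2SiCl, DMPU, −78 to 0 °C; pentane, filtration, no aqueous work-up
Reagents that add atoms: tert-butyldimethylsilyl chloride, CC(C)(C)[Si](C)(C)Cl
Why: Kinetic ester enolisation with LDA in THF without a donor cosolvent should give the enolate whose alkoxy group is cis to the α-substituent (C-3), and O-silylation fixes the (1E,3E) silyl ketene acetal in which the tether oxygen is the inside substituent of the diene (silyl ketene acetal formation as used for Ireland–Claisen substrates).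

Step 6
Reactants: 11 tert-butyl({(1E,3E)-1-{[(1S,2R)-1-(3,4-dimethoxyphenyl)-2-methylbut-3-en-1-yl]oxy}-4-methoxybuta-1,3-dien-1-yl}oxy)dimethylsilane
Product: 13 (4S,6R)-6-[(1S,2R)-1-(3,4-dimethoxyphenyl)-1-hydroxypropan-2-yl]-4-methoxycyclohex-2-en-1-one, via bicyclic silyl ketal 12 (not isolated)
Conditions: toluene (0.01 mol/L), 2,6-di-tert-butyl-4-methylphenol (cat.), sealed tube, 170 °C; then Bu4NF, AcOH, THF, 0 °C
Reagents that add atoms: none
Why: Proposed new method: on heating, the (1E,3E)-1,1,4-trioxygenated diene of 11 (an ester-derived O-silyl ketene acetal, HOMO raised by three oxygen donors) should add across the tethered, unactivated vinyl group in a concerted, asynchronous [4π+2π] cycloaddition; the closest known reaction types are the type 1 intramolecular Diels–Alder reaction of 1,3,8-nonatrienes with a (Z)-configured diene and the intermolecular Diels–Alder reactions of vinylketene acetals, and the new element is that the ester oxygen itself is the first tether atom. Two rings close together: the carbocycle by suprafacial [4+2] union (ketal carbon to the internal alkene carbon, methoxy-bearing terminus to the CH2), and a temporary tetrahydrofuran through the three-atom O–CHAr–CHMe tether, which, because the tether oxygen is the inside substituent of the diene terminus, can reach the alkene only with the tether carbon exo, so that a single, cis-fused hexahydrobenzofuran mode is open. The one new stereocentre that survives, C-5 of 12 (C-4 of enone 13), is set by the (3E) enol ether geometry, which places OMe outside and hence trans to the exo tether carbon, together with the π-face of the vinyl group, which is chosen by the adjacent methyl-bearing centre: its C–H eclipses the alkene (least allylic strain), its methyl group points away from the incoming diene, and methyl and aryl thereby sit on the convex face of the forming bicycle. The two ring-fusion centres of 12 are transient (the ketal carbon is erased on cleavage and C-3a is enolised in step 7), so the only selectivity the step needs is this π-facial one, while regiochemistry is fixed by the tether. Bu4NF buffered with AcOH then removes silicon and the hemiketal opens to the enone carbonyl and the free benzylic hydroxyl, under conditions that should neither ionise the allylic methyl ether nor promote loss of methanol.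

Step 7
Reactants: 13 (4S,6R)-6-[(1S,2R)-1-(3,4-dimethoxyphenyl)-1-hydroxypropan-2-yl]-4-methoxycyclohex-2-en-1-one
Product: 15 (4S,6S)-6-[(1S,2R)-1-(3,4-dimethoxyphenyl)-1-hydroxypropan-2-yl]-4-methoxy-6-(prop-2-en-1-yl)cyclohex-2-en-1-one, via dilithium alkoxide enolate 14 (not isolated)
Conditions: LDA (2.2 equiv), THF, −78 °C; allyl bromide (1.2 equiv), −78 to −40 °C; then AcOH
Reagents that add atoms: allyl bromide, C=CCBr
Why: Kinetic α′-deprotonation (cross-conjugated enolate, hydroxyl carried as its lithium alkoxide) followed by enolate C-allylation creates the quaternary centre; allyl bromide should approach anti to the pseudoaxial 4-methoxy group and anti to the CH(OLi)Ar part of the side chain, whose C–H eclipses the enolate (1,3-allylic strain), both elements being matched for (6S).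

**Compound list**
1 | 3,4-dimethoxybenzaldehyde | COc1ccc(C=O)cc1OC | starting material
2 | 2-[(2Z)-but-2-en-1-yl]-4,4,5,5-tetramethyl-1,3,2-dioxaborolane ((Z)-crotylboronic acid pinacol ester) | C/C=C\CB1OC(C)(C)C(C)(C)O1 | starting material
3 | 2-{[(1S,2R)-1-(3,4-dimethoxyphenyl)-2-methylbut-3-en-1-yl]oxy}-4,4,5,5-tetramethyl-1,3,2-dioxaborolane | C=C[C@@H](C)[C@H](OB1OC(C)(C)C(C)(C)O1)c1ccc(OC)c(OC)c1 | intermediate
4 | (1S,2R)-1-(3,4-dimethoxyphenyl)-2-methylbut-3-en-1-ol | C=C[C@@H](C)[C@H](O)c1ccc(OC)c(OC)c1 | intermediate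
5 | 4-methoxybut-2-ynoic acid | COCC#CC(=O)O | starting material
6 | (1S,2R)-1-(3,4-dimethoxyphenyl)-2-methylbut-3-en-1-yl 4-methoxybut-2-ynoate | COCC#CC(=O)O[C@H](c1ccc(OC)c(OC)c1)[C@H](C)C=C | intermediate
7 | (1S,2R)-1-(3,4-dimethoxyphenyl)-2-methylbut-3-en-1-yl (2Z)-4-methoxybut-2-enoate | COC/C=C\C(=O)O[C@H](c1ccc(OC)c(OC)c1)[C@H](C)C=C | intermediate
8 | lithium (3E)-dienolate of 7, OLi cis to C-3 | [Li+].CO/C=C/C=C(\[O-])/O[C@H](c1ccc(OC)c(OC)c1)[C@H](C)C=C | intermediate
9 | (1S,2R)-1-(3,4-dimethoxyphenyl)-2-methylbut-3-en-1-yl (3E)-4-methoxybut-3-enoate | CO/C=C/CC(=O)O[C@H](c1ccc(OC)c(OC)c1)[C@H](C)C=C | intermediate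
10 | lithium (3E)-dienolate of 9, OLi trans to C-3 | [Li+].CO/C=C/C=C(/[O-])\O[C@H](c1ccc(OC)c(OC)c1)[C@H](C)C=C | intermediate
11 | tert-butyl({(1E,3E)-1-{[(1S,2R)-1-(3,4-dimethoxyphenyl)-2-methylbut-3-en-1-yl]oxy}-4-methoxybuta-1,3-dien-1-yl}oxy)dimethylsilane | CO/C=C/C=C(/O[Si](C)(C)C(C)(C)C)\O[C@H](c1ccc(OC)c(OC)c1)[C@H](C)C=C | intermediate
12 | tert-butyl{[(2S,3R,3aR,5S,7aS)-2-(3,4-dimethoxyphenyl)-5-methoxy-3-methyl-2,3,3a,4,5,7a-hexahydro-1-benzofuran-7a-yl]oxy}dimethylsilane (cis-fused) | C[C@H]1[C@@H](c2ccc(OC)c(OC)c2)O[C@]2(O[Si](C)(C)C(C)(C)C)C=C[C@@H](OC)C[C@H]12 | intermediate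
13 | (4S,6R)-6-[(1S,2R)-1-(3,4-dimethoxyphenyl)-1-hydroxypropan-2-yl]-4-methoxycyclohex-2-en-1-one | O=C1C=C[C@@H](OC)C[C@@H]1[C@@H](C)[C@H](O)c1ccc(OC)c(OC)c1 | intermediate
14 | dilithium alkoxide and cross-conjugated enolate of 13 | [Li+].[Li+].[O-]C1=C([C@@H](C)[C@H]([O-])c2ccc(OC)c(OC)c2)C[C@H](OC)C=C1 | intermediate
15 | (4S,6S)-6-[(1S,2R)-1-(3,4-dimethoxyphenyl)-1-hydroxypropan-2-yl]-4-methoxy-6-(prop-2-en-1-yl)cyclohex-2-en-1-one | C=CC[C@@]1([C@@H](C)[C@H](O)c2ccc(OC)c(OC)c2)C[C@H](OC)C=CC1=O | target

Total step count: 7. Longest linear sequence: 7 steps (from 1; 5 enters at step 2).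

**Steps most likely to fail**

1. Step 6 (proposed new method). The unactivated vinyl group may engage too slowly, so that O-to-C silyl migration, ionisation of the electron-rich benzylic C–O bond of the ketene acetal, or loss of π-facial control competes.

2. Step 7. γ-Deprotonation with loss of methanol (aromatisation), O-allylation of the alkoxide, or weak facial control may compete with the desired C-allylation. The fallback sets out from 13 and comes back at 15.
   - Et3SiCl/imidazole gives (4S,6R)-6-[(1S,2R)-1-(3,4-dimethoxyphenyl)-1-(triethylsilyloxy)propan-2-yl]-4-methoxycyclohex-2-en-1-one F1.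
   - LiN(SiMe3)2, TMEDA and allyl chloroformate at −78 °C give the allyl enol carbonate (4S)-2-[(1S,2R)-1-(3,4-dimethoxyphenyl)-1-(triethylsilyloxy)propan-2-yl]-4-methoxycyclohexa-1,5-dien-1-yl prop-2-en-1-yl carbonate F2.
   - Decarboxylative allylation with Pd2(dba)3 and the t-Bu-PHOX antipode that matches the substrate bias gives the triethylsilyl ether of the target F3.
   - Bu4NF gives 15.

3. Step 5. Enolate geometry may erode (mixture of C1=C2 isomers), or the ketene acetal may suffer C-silylation or hydrolysis. The fallback sets out from 7 and comes back at 13, bypassing step 4.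
   - Chelation-controlled γ-deprotonation of 7 (LDA, THF, −78 °C) with in situ silylation (t-BuMe2SiCl, DMPU) gives the geometrically defined isomer tert-butyl({(1Z,3E)-1-{[(1S,2R)-1-(3,4-dimethoxyphenyl)-2-methylbut-3-en-1-yl]oxy}-4-methoxybuta-1,3-dien-1-yl}oxy)dimethylsilane F4, with the tether oxygen outside.
   - Heating as in step 6 must then pass through the tether-exo mode to the trans-fused ketal tert-butyl{[(2S,3R,3aR,5S,7aR)-2-(3,4-dimethoxyphenyl)-5-methoxy-3-methyl-2,3,3a,4,5,7a-hexahydro-1-benzofuran-7a-yl]oxy}dimethylsilane F5, which carries the same C-5 configuration.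
   - Bu4NF/AcOH gives 13.
   - The price is that the cis-fused mode, which would give the C-4 epimer, is no longer excluded.

Further compounds
F1 | step 7 | (4S,6R)-6-[(1S,2R)-1-(3,4-dimethoxyphenyl)-1-(triethylsilyloxy)propan-2-yl]-4-methoxycyclohex-2-en-1-one | O=C1C=C[C@@H](OC)C[C@@H]1[C@@H](C)[C@H](O[Si](CC)(CC)CC)c1ccc(OC)c(OC)c1
F2 | step 7 | (4S)-2-[(1S,2R)-1-(3,4-dimethoxyphenyl)-1-(triethylsilyloxy)propan-2-yl]-4-methoxycyclohexa-1,5-dien-1-yl prop-2-en-1-yl carbonate | C=CCOC(=O)OC1=C([C@@H](C)[C@H](O[Si](CC)(CC)CC)c2ccc(OC)c(OC)c2)C[C@H](OC)C=C1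
F3 | step 7 | (4S,6S)-6-[(1S,2R)-1-(3,4-dimethoxyphenyl)-1-(triethylsilyloxy)propan-2-yl]-4-methoxy-6-(prop-2-en-1-yl)cyclohex-2-en-1-one | C=CC[C@@]1([C@@H](C)[C@H](O[Si](CC)(CC)CC)c2ccc(OC)c(OC)c2)C[C@H](OC)C=CC1=O
F4 | step 5 | tert-butyl({(1Z,3E)-1-{[(1S,2R)-1-(3,4-dimethoxyphenyl)-2-methylbut-3-en-1-yl]oxy}-4-methoxybuta-1,3-dien-1-yl}oxy)dimethylsilane | CO/C=C/C=C(\O[Si](C)(C)C(C)(C)C)/O[C@H](c1ccc(OC)c(OC)c1)[C@H](C)C=C
F5 | step 5 | tert-butyl{[(2S,3R,3aR,5S,7aR)-2-(3,4-dimethoxyphenyl)-5-methoxy-3-methyl-2,3,3a,4,5,7a-hexahydro-1-benzofuran-7a-yl]oxy}dimethylsilane (trans-fused) | C[C@H]1[C@@H](c2ccc(OC)c(OC)c2)O[C@@]2(O[Si](C)(C)C(C)(C)C)C=C[C@@H](OC)C[C@H]12
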